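Count what is left.

| flask | starting material | protic impurity | remark | time |
|---|---|---|---|---|
| winter | 1.5 M (in portions, 3) | 0.90 M | run made earlier; portions every 1.5 h |  |
| spring | 2.2 M (in portions, 3) | 0.90 M | run made earlier; portions every 1.5 h |  |
| flask | 3.0 M (in portions, 3) | 0.900 M | the portions of starting material follow each other after 1.5 h, the first at the start | 15 d |

| run | time / d | starting material / % | target / % |
|---|---|---|---|
| winter | 1.67 | 15.9 | 25.4 |
| winter | 5.00 | 9.8 | 15.8 |
| winter | 8.00 | 8.6 | 13.7 |
| winter | 12.0 | 7.1 | 12.0 |
| winter | 20.0 | 7.3 | 10.9 |
| spring | 4.00 | 12.3 | 18.7 |
| spring | 8.00 | 10.1 | 15.8 |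
| spring | 10.0 | 10.2 | 15.6 |
| spring | 15.0 | 10.4 | 15.7 |
| spring | 20.0 | 10.0 | 14.2 |

(readings scatter by 0.5 percentage points)

- how much of the starting material has reacted by 15 d
- how much target there is at 15 d, in percent of the starting material charged

- a reading or a percentage of target counts all its forms, free or not
- what has gone from starting material into another species counts as reacted, even if it can come back

Two chemists dispute this flask. The first holds that percentages ignore the charge. Her evidence is real: target over starting material at 20.0 d reads 1.49 in the winter run and 1.42 in the spring run. So she takes the spring target at 15.0 d, 15.7 %, for the flask.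

I hold the second view. The protic impurity is the limiting reagent: it removes its own amount of starting material, one for one, and the remainder shares out in one proportion. The charge then acts through the fraction left, one minus impurity over charge. That is 0.400 in the winter run, 0.591 in the spring run and 0.700 in the flask.

The last target readings are 10.9 % and 14.2 %, a gap of 3.3 percentage points against a scatter of 0.5 points. Divided by the fraction left, they give 27.2 % and 24.0 %. Their mean, 25.6 %, is the target's share of the fraction left.

The spring target reads 15.8 % at 8.00 d and 14.2 % at 20.0 d, a drop of 1.6 points against a scatter of 0.5 points, so these readings show no plateau. I take the last readings to stand for 15 d, and that is an assumption. My flask then holds 17.9 % target. The same division on starting material gives 87.7 % reacted.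

The forecast takes my side, saying the loss “looks like a fixed amount”, but its 88 % reacted and 17.5 % target come from its own straight line in the charge.

The flask gives 88.4 % reacted and 17.8 % target.

    starting material + protic impurity → quenched substrate (k = 5.71 × 10⁻⁴ M⁻¹ min⁻¹)
    starting material ⇌ isomer of the product B (K = 2.50, k = 4.61 × 10⁻⁴ min⁻¹)
    starting material ⇌ isomer of the product A (K = 1.00, k = 6.81 × 10⁻⁴ min⁻¹)
    crystals ⇌ target, rate k4*(cs4 - [target]) while solid is left; crystals form when [target] > cs4 (solubility = 1.50 M, k = 0.0875 min⁻¹)
    starting material ⇌ target (K = 1.53, k = 0.00200 min⁻¹)

That target stands 2.1 points above the first chemist's spring reading. At 15.0 d the flask holds 29.8 % quenched substrate, with 0.64 % of the impurity's own charge left. Her fixed percentage has its region where the bite is small. A neighbour flask, the same recipe with 0.23 M of impurity, has 0.0767 equiv of it, so its fraction left is 0.923. The share then gives 23.6 % target. The neighbour flask holds 23.5 %.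

All runs were computed for substances that don't exist, and the scatter is random.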